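The angular methyl C20 is disconnected from C10: it is traced back to a 5β,10β-methylene bridge and this to a 20-nor 5(10)-ene. The key step exploits the fact that C20 on C10, the 6β-oxygen of ring B and the C19 oxygen on C4 of ring A all sit on the β face of the trans A/B decalin. The zinc alkoxides of 6β-OH and 19-OH deliver CH2 to C5=C10, forming C10–C20 and C5–C20 and setting C5 and C10 in one operation. The precursor is a tetralone-derived octalin diol carrying quaternary C4, a C3 ketal and a 9α-silyl ether; the C5–C20 bond is cut reductively afterwards.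

Key step: step 9

Remarks on the chemistry:
- Atom numbers are labdane numbers throughout (tetralone C1 = C6, C8 = C4, C7 = C3, C4 = C9).
- The target is read from its SMILES as 3α- and 19-isovalerate, 6β-OH, 5α-H, 10β-methyl, 4α-methyl, 13E.
- The C9 oxygen is a spectator whose stereocentre is erased later. It is still set as 9α by catalyst control, so that every intermediate is one isomer and the silyl ether lies on the α face.
- After the key step, C6 and C19 are tied up as a non-enolisable lactone, so that C9 is the only carbonyl during enolate chemistry. C19 is acylated before the C3 ketone is unmasked, so that no 4-hydroxymethyl-3-ketone (retro-aldol risk) ever exists.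
- The C8-methyl ketone is carried as a mixture of C8 epimers, which converge when C8 becomes sp2.

Step 1
Reactants: 1 7-methoxy-1-tetralone
Product: 2 (R)-7-methoxy-1,2,3,4-tetrahydronaphthalen-1-ol
Conditions: RuCl[(R,R)-TsDPEN](p-cymene) (divalent ruthenium, 1 mol%), HCO2H/Et3N (5:2), 40 °C
Reagents that add atoms: none
Why: Noyori asymmetric transfer hydrogenation of an aryl alkyl ketone, in which the (R,R)-diamine ligand gives the (R)-carbinol that becomes C6 with its oxygen β.

Step 2
Reactants: 2 (R)-7-methoxy-1,2,3,4-tetrahydronaphthalen-1-ol; 3 carbon dioxide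
Product: 6 tricyclic aryl lactone with the C4 carboxyl closed onto the 6β-oxygen (3-OMe), via C4-lithio lithium alkoxide 4 (not isolated), via hydroxy acid 5 (not isolated)
Conditions: n-BuLi (2.4 equiv), TMEDA, hexane/toluene, 0 → 40 °C; CO2, −78 °C → rt; 2 M HCl, rt
Reagents that add atoms: carbon dioxide, O=C=O
Why: Directed ortho-metalation at the position flanked by the methoxy group and the alkoxide-bearing carbon (the same pattern that turns 3-methoxybenzyl alcohol into 7-methoxyphthalide), followed by carboxylation and acid-induced lactonisation, none of which touches the C6 stereocentre.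

Step 3
Reactants: 6 tricyclic aryl lactone
Product: 7 9-oxo aryl lactone
Conditions: CrO3, AcOH/H2O (9:1), 15 °C → rt
Reagents that add atoms: chromium trioxide, O=[Cr](=O)=O
Why: Benzylic oxidation by hexavalent chromium at C9, the only free benzylic methylene and the one para to the methoxy group, while the C6–H is deactivated by its acyloxy substituent.

Step 4
Reactants: 7 9-oxo aryl lactone
Product: 8 9α-hydroxy aryl lactone (6R,9R)
Conditions: RuCl[(R,R)-TsDPEN](p-cymene) (divalent ruthenium, 2 mol%), HCO2H/Et3N (5:2), DMF, 40 °C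
Reagents that add atoms: none
Why: A second Noyori asymmetric transfer hydrogenation, where catalyst control gives the (9R)-alcohol trans to the C6 oxygen.

Step 5
Reactants: 8 9α-hydroxy aryl lactone; 9 iodomethane
Product: 13 3-oxo-9α-hydroxy-4α-methyl-20-nor-5(10)-en-19,6β-olide, via ring-opened trilithium salt 10 (not isolated), via Birch dienolate 11 (not isolated), via methylated enol ether acid 12 (not isolated)
Conditions: LiOH·H2O (1.0 equiv), THF/H2O, rt, then dry; LiNH2 (2 equiv, from Li and cat. Fe(NO3)3 in NH3), then Li (excess), NH3/THF, −78 °C; MeI, −78 → −33 °C; NH4Cl; aq. oxalic acid, THF, 0 °C → rt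
Reagents that add atoms: iodomethane, CI; water, O; lithium hydroxide, [Li+].[OH-]
Why: Birch reductive alkylation of an ortho-methoxybenzoate, in which the carboxylate directs 1,4-reduction to C4/C1 and the dienolate is C-methylated at C4 while both benzylic oxygens are protected from hydrogenolysis as alkoxides; methylation anti to the pseudoaxial C6 alkoxide should dominate, and only that C4 epimer (carboxyl cis to the 6β-oxygen) can relactonise under the mild acid that also hydrolyses the enol ether to the C3 ketone, so the lactone acts as a stereochemical filter.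

Step 6
Reactants: 13 3-oxo-9α-hydroxy lactone
Product: 14 9α-TBS ether of 13
Conditions: TBSCl, imidazole, DMF, rt
Reagents that add atoms: tert-butyldimethylsilyl chloride, C[Si](C)(Cl)C(C)(C)C
Why: Standard silylation of the secondary allylic alcohol, giving a bulky ether that binds zinc poorly and later screens the α face.

Step 7
Reactants: 14 9α-TBS ether
Product: 15 3,3-ethylenedioxy (dioxolane) lactone
Conditions: TMSOCH2CH2OTMS, TMSOTf (5 mol%), CH2Cl2, −78 → −20 °C
Reagents that add atoms: 1,2-bis(trimethylsilyloxy)ethane, C[Si](C)(C)OCCO[Si](C)(C)C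
Why: TMSOTf-catalysed ketalisation with the bis-silyl ether of ethylene glycol runs aprotically at low temperature, so the hindered C3 ketone is protected without ionising the allylic lactone or the allylic silyl ether.

Step 8
Reactants: 15 dioxolane lactone
Product: 16 20-nor-5(10)-ene-6β,19-diol (3-dioxolane, 9α-OTBS)
Conditions: LiAlH4, THF, 0 °C → rt
Reagents that add atoms: none
Why: Hydride reduction of the lactone to the diol touches no stereocentre, so 6β-OH and the 4β-CH2OH stay on the same face.

Step 9
Reactants: 16 20-nor-5(10)-ene-6β,19-diol; 17 diiodomethane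
Product: 19 5β,10β-methano-6β,19-diol (3-dioxolane, 9α-OTBS), via bis(ethylzinc) dialkoxide 18 (not isolated)
Conditions: Et2Zn (5 equiv), CH2I2 (10 equiv), CH2Cl2, −10 °C → rt; aq. NH4Cl
Reagents that add atoms: diiodomethane, ICI
Why: Simmons–Smith cyclopropanation in its Furukawa form: Et2Zn turns both hydroxyls into zinc alkoxides (18), and an iodomethylzinc unit held there transfers CH2 to C5=C10 through a concerted butterfly transition state, forming C10–C20 and C5–C20 together. The closest known reaction type is the hydroxyl-directed cyclopropanation of tetrasubstituted cyclic allylic alcohols, as practised on steroidal 5(10)-enes. The three-membered ring closes by a single suprafacial (2+1) methylene addition, not by stepwise ring closure. C5 and C10 are set together by the allylic 6β-oxygen on C6 and the homoallylic C19 oxygen on C4, which both sit on the β face and hold the carbenoid there. The step needs only facial selectivity (β over α), since there is one alkene; it is secured by the two β-alkoxides and reinforced sterically by the pseudoaxial 4α-methyl and the bulky, poorly coordinating 9α-silyloxy group on the α face.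

Step 10
Reactants: 19 5β,10β-methano-6β,19-diol
Product: 20 5β,10β-methano-6-oxo-19-al
Conditions: (COCl)2, DMSO, CH2Cl2, −78 °C; Et3N, −78 → 0 °C
Reagents that add atoms: none
Why: Swern oxidation activates both hydroxyls as alkoxysulfonium ions before base is added, so the 1,4-diol goes to the keto aldehyde without passing through a lactol, under conditions that spare the cyclopropane, ketal and silyl ether.

Step 11
Reactants: 20 keto aldehyde
Product: 21 5β,10β-methano-6-oxo-19-oic acid
Conditions: NaClO2, NaH2PO4, 2-methyl-2-butene, t-BuOH/H2O, rt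
Reagents that add atoms: sodium chlorite, [Na+].[O-]Cl=O
Why: Pinnick oxidation of the non-enolisable neopentyl aldehyde gives a carboxylate that is inert to dissolving metal.

Step 12
Reactants: 21 cyclopropyl keto acid
Product: 23 10β-methyl-5α-H-6-oxo-19-oic acid (3-dioxolane, 9α-OTBS), via dilithium enolate carboxylate 22 (not isolated)
Conditions: Li (6 equiv), NH3/THF, −78 °C; solid NH4Cl
Reagents that add atoms: none
Why: Dissolving-metal reductive cleavage of a cyclopropyl ketone breaks the cyclopropane bond best aligned with the carbonyl π system, here the exocyclic C5–C20 bond, so C20 stays on C10 as the β-methyl and the C5 enolate is protonated from the open α face to the trans ring fusion.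

Step 13
Reactants: 23 6-oxo-19-oic acid
Product: 25 19,6β-olide (3-dioxolane, 9α-OTBS, 10β-methyl, 5α-H), via 6β-hydroxy acid 24 (not isolated)
Conditions: NaBH4, EtOH/THF, 0 °C → rt; AcOH to pH 4, rt
Reagents that add atoms: none
Why: Borohydride attacks the C6 ketone from the α face, because the β face is blocked by the axial C20 methyl and C19 carboxylate, and the resulting axial 6β-alcohol lactonises onto the syn-axial carboxyl, which masks C6–O and C19 in a lactone that cannot enolise.

Step 14
Reactants: 25 silylated lactone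
Product: 26 9α-hydroxy-19,6β-olide
Conditions: Bu4NF, THF, 50 °C; aq. NH4Cl
Reagents that add atoms: none
Why: Fluoride-induced cleavage of the silyl ether, to which the ketal and lactone are inert.

Step 15
Reactants: 26 9α-hydroxy lactone
Product: 27 9-oxo-19,6β-olide
Conditions: Dess–Martin periodinane, NaHCO3, CH2Cl2, rt
Reagents that add atoms: none
Why: Dess–Martin oxidation of the single free secondary alcohol, which also erases the auxiliary C9 stereocentre.

Step 16
Reactants: 27 9-oxo lactone; 9 iodomethane
Product: 29 8-methyl-9-oxo-19,6β-olide (C8 epimers), via lithium enolate 28 (not isolated)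
Conditions: LiN(i-Pr)2 (1.1 equiv), THF, −78 °C; MeI, −78 → 0 °C
Reagents that add atoms: iodomethane, CI
Why: Ketone enolate alkylation at C8, the only enolisable position because C10 and the lactone α-carbon C4 are quaternary; the C8 configuration is irrelevant since C8 becomes sp2 in the next step.

Step 17
Reactants: 29 8-methyl-9-oxo lactone
Product: 31 8-en-9-yl triflate, via potassium enolate 30 (not isolated)
Conditions: KN(SiMe3)2, THF, −78 → −20 °C; PhNTf2, −78 °C → rt
Reagents that add atoms: N-phenylbis(trifluoromethanesulfonimide), O=S(=O)(N(c1ccccc1)S(=O)(=O)C(F)(F)F)C(F)(F)F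
Why: Enol triflate formation from the only possible (tetrasubstituted) enolate, as is routine for 2,2,6-trimethylcyclohexanone, which fixes the position of the future 8(9)-alkene.

Step 18
Reactants: 31 8-en-9-yl triflate; 32 2-methyl-2-vinyl-1,3-dioxolane
Product: 34 14,15-dinorlabd-8-ene 3,13-bis(dioxolane) 19,6β-olide, via B-alkyl-9-BBN 33 (not isolated)
Conditions: 32, 9-BBN-H, THF, rt; then 31, PdCl2(dppf) (divalent palladium, 10 mol%), AsPh3, Cs2CO3, DMF/THF/H2O, 60 °C
Reagents that add atoms: 2-methyl-2-vinyl-1,3-dioxolane, C=CC1(C)OCCO1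
Why: B-alkyl Suzuki–Miyaura coupling, in which anti-Markovnikov hydroboration gives a primary alkylborane that couples with the cyclohexenyl triflate in the way established for 2,6,6-trimethylcyclohexenyl triflates, attaching C11–C13 and C16 with C13 masked as a ketal.

Step 19
Reactants: 34 bis-ketal lactone
Product: 35 6β,19-diol bis-ketal
Conditions: LiAlH4, THF, 0 °C → rt
Reagents that add atoms: none
Why: Hydride reduction of the lactone returns the 6β,19-diol at a stage where only ketals and an unactivated alkene are present.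

Step 20
Reactants: 35 6β,19-diol bis-ketal; 36 isovaleric anhydride
Product: 37 19-O-isovalerate of 35
Conditions: (i-BuCO)2O (1.2 equiv), Et3N, DMAP (cat.), CH2Cl2, 0 °C
Reagents that add atoms: isovaleric anhydride, CC(C)CC(=O)OC(=O)CC(C)C
Why: DMAP-catalysed acylation selects the primary C19 alcohol, since the axial 6β-OH is syn-diaxial to both the C20 methyl and the C19 substituent and should not compete.

Step 21
Reactants: 37 19-O-isovalerate bis-ketal
Product: 38 6β-hydroxy-19-isovaleryloxy-14,15-dinorlabd-8-ene-3,13-dione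
Conditions: 1 M aq. HCl/THF, rt
Reagents that add atoms: water, O
Why: Acid-catalysed hydrolysis of both dioxolanes, safe against retro-aldol loss of formaldehyde because the C19 oxygen is already acylated.

Step 22
Reactants: 38 3,13-dione; 39 allyl diethylphosphonoacetate
Product: 40 allyl (13E)-6β-hydroxy-19-isovaleryloxy-3-oxolabda-8,13-dien-15-oate
Conditions: NaH, 39, THF, 0 °C; then 38, rt → 45 °C
Reagents that add atoms: allyl diethylphosphonoacetate, CCOP(=O)(CC(=O)OCC=C)OCC
Why: Horner–Wadsworth–Emmons olefination, in which the phosphonate anion reacts with the unhindered methyl ketone and not with the α-quaternary C3 ketone and gives mainly the (E)-trisubstituted enoate, the minor Z isomer being removed by chromatography.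

Step 23
Reactants: 40 3-oxo allyl ester
Product: 41 allyl (13E)-3α,6β-dihydroxy-19-isovaleryloxylabda-8,13-dien-15-oate
Conditions: LiBH(s-Bu)3 (2.5 equiv), THF, −78 °C; aq. NH4Cl
Reagents that add atoms: none
Why: Reduction with a bulky trialkylborohydride proceeds by equatorial attack on the 4,4-disubstituted 3-ketone and gives the axial 3α-alcohol, while the esters and the β,β-disubstituted enoate are not reduced at −78 °C.

Step 24
Reactants: 41 3α,6β-diol; 36 isovaleric anhydride
Product: 42 allyl (13E)-6β-hydroxy-3α,19-bis(isovaleryloxy)labda-8,13-dien-15-oate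
Conditions: (i-BuCO)2O, DMAP, pyridine, rt → 40 °C
Reagents that add atoms: isovaleric anhydride, CC(C)CC(=O)OC(=O)CC(C)C
Why: DMAP-catalysed acylation reaches the axial 3α-OH, whereas the 6β-OH, shielded by two syn-axial substituents, is expected to stay free.

Step 25
Reactants: 42 allyl ester
Product: 43 (13E)-6β-hydroxy-3α,19-bis(isovaleryloxy)labda-8,13-dien-15-oic acid (CNP0333611.1)
Conditions: Pd(PPh3)4 (zerovalent palladium, 5 mol%), morpholine, THF, rt
Reagents that add atoms: none
Why: Tsuji–Trost deallylation with morpholine as allyl acceptor frees the acid under neutral conditions that leave both isovalerates, the 6β-OH and both alkenes untouched.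

Compound list
1 | 7-methoxy-1-tetralone | COc1ccc2CCCC(=O)c2c1 | starting material
2 | (R)-7-methoxy-1,2,3,4-tetrahydronaphthalen-1-ol | COc1ccc2CCC[C@@H](O)c2c1 | intermediate
3 | carbon dioxide | O=C=O | starting material
4 | C4-lithio lithium alkoxide of 2 | COc1ccc2CCC[C@@H](O[Li])c2c1[Li] | intermediate (not isolated)
5 | (R)-8-hydroxy-2-methoxy-5,6,7,8-tetrahydronaphthalene-1-carboxylic acid | COc1ccc2CCC[C@@H](O)c2c1C(=O)O | intermediate (not isolated)
6 | tricyclic aryl lactone (C4 carboxyl on the 6β-oxygen, 3-OMe) | COc1ccc2CCC[C@H]3OC(=O)c1c23 | intermediate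
7 | 9-oxo aryl lactone | COc1ccc2C(=O)CC[C@H]3OC(=O)c1c23 | intermediate
8 | 9α-hydroxy aryl lactone (6R,9R) | COc1ccc2[C@H](O)CC[C@H]3OC(=O)c1c23 | intermediate
9 | iodomethane | CI | starting material
10 | trilithium salt of the ring-opened 6β,9α-dihydroxy acid | [Li+].[Li+].[Li+].COc1ccc2[C@H]([O-])CC[C@@H]([O-])c2c1C([O-])=O | intermediate (not isolated)
11 | tetralithium Birch dienolate (C4 enediolate, 2-ene and 5(10)-ene) | [Li+].[Li+].[Li+].[Li+].COC1=CCC2=C(C1=C([O-])[O-])[C@H]([O-])CC[C@H]2[O-] | intermediate (not isolated)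
12 | 4α-methyl-3-methoxy-2,5(10)-diene-6β,9α-dihydroxy-19-oic acid | C[C@@]1(C(=O)O)C2=C(CC=C1OC)[C@H](O)CC[C@H]2O | intermediate (not isolated)
13 | 3-oxo-9α-hydroxy-4α-methyl-20-nor-5(10)-en-19,6β-olide | C[C@]12C(=O)CCC3=C1[C@H](OC2=O)CC[C@H]3O | intermediate
14 | 9α-TBS ether of 13 | C[C@]12C(=O)CCC3=C1[C@H](OC2=O)CC[C@H]3O[Si](C)(C)C(C)(C)C | intermediate
15 | 3,3-ethylenedioxy-9α-OTBS-20-nor-5(10)-en-19,6β-olide | C[C@]12C3(OCCO3)CCC4=C1[C@H](OC2=O)CC[C@H]4O[Si](C)(C)C(C)(C)C | intermediate
16 | 20-nor-5(10)-ene-6β,19-diol (3-dioxolane, 9α-OTBS), key-step precursor | C[C@@]1(CO)C2=C(CCC13OCCO3)[C@H](O[Si](C)(C)C(C)(C)C)CC[C@H]2O | intermediate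
17 | diiodomethane | ICI | starting material
18 | bis(ethylzinc) 6β,19-dialkoxide of 16 | C[C@@]1(CO[Zn]CC)C2=C(CCC13OCCO3)[C@H](O[Si](C)(C)C(C)(C)C)CC[C@H]2O[Zn]CC | intermediate (not isolated)
19 | 5β,10β-methano-6β,19-diol (3-dioxolane, 9α-OTBS), key-step product | C[C@@]1(CO)[C@@]23C[C@@]3(CCC14OCCO4)[C@H](O[Si](C)(C)C(C)(C)C)CC[C@H]2O | intermediate
20 | 5β,10β-methano-6-oxo-19-al | C[C@@]1(C=O)[C@@]23C[C@@]3(CCC14OCCO4)[C@H](O[Si](C)(C)C(C)(C)C)CCC2=O | intermediate
21 | 5β,10β-methano-6-oxo-19-oic acid | C[C@@]1(C(=O)O)[C@@]23C[C@@]3(CCC14OCCO4)[C@H](O[Si](C)(C)C(C)(C)C)CCC2=O | intermediate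
22 | dilithium 5-en-6-olate 19-carboxylate (10β-methyl) | [Li+].[Li+].C[C@@]1(C(=O)[O-])C2=C([O-])CC[C@@H](O[Si](C)(C)C(C)(C)C)[C@@]2(C)CCC13OCCO3 | intermediate (not isolated)
23 | 10β-methyl-5α-H-6-oxo-19-oic acid (3-dioxolane, 9α-OTBS) | C[C@@]1(C(=O)O)[C@@H]2C(=O)CC[C@@H](O[Si](C)(C)C(C)(C)C)[C@@]2(C)CCC13OCCO3 | intermediate
24 | 6β-hydroxy-19-oic acid | C[C@@]1(C(=O)O)[C@@H]2[C@H](O)CC[C@@H](O[Si](C)(C)C(C)(C)C)[C@@]2(C)CCC13OCCO3 | intermediate (not isolated)
25 | 19,6β-olide (3-dioxolane, 9α-OTBS) | C[C@]12[C@@H]3[C@H](OC1=O)CC[C@@H](O[Si](C)(C)C(C)(C)C)[C@@]3(C)CCC24OCCO4 | intermediate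
26 | 9α-hydroxy-19,6β-olide | C[C@]12[C@@H]3[C@H](OC1=O)CC[C@@H](O)[C@@]3(C)CCC24OCCO4 | intermediate
27 | 9-oxo-19,6β-olide | C[C@]12[C@@H]3[C@H](OC1=O)CCC(=O)[C@@]3(C)CCC24OCCO4 | intermediate
28 | lithium 8-en-9-olate of 27 | [Li+].C[C@]12[C@@H]3[C@H](OC1=O)CC=C([O-])[C@@]3(C)CCC24OCCO4 | intermediate (not isolated)
29 | 8-methyl-9-oxo-19,6β-olide (C8 epimers) | C[C@]12[C@@H]3[C@H](OC1=O)CC(C)C(=O)[C@@]3(C)CCC24OCCO4 | intermediate
30 | potassium 8-en-9-olate of 29 | [K+].C[C@]12[C@@H]3[C@H](OC1=O)CC(C)=C([O-])[C@@]3(C)CCC24OCCO4 | intermediate (not isolated)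
31 | 8-en-9-yl triflate | C[C@]12[C@@H]3[C@H](OC1=O)CC(C)=C(OS(=O)(=O)C(F)(F)F)[C@@]3(C)CCC24OCCO4 | intermediate
32 | 2-methyl-2-vinyl-1,3-dioxolane | C=CC1(C)OCCO1 | starting material
33 | B-[2-(2-methyl-1,3-dioxolan-2-yl)ethyl]-9-BBN | CC1(CCB2C3CCCC2CCC3)OCCO1 | intermediate (not isolated)
34 | 14,15-dinorlabd-8-ene 3,13-bis(dioxolane) 19,6β-olide | C[C@]12[C@@H]3[C@H](OC1=O)CC(C)=C(CCC5(C)OCCO5)[C@@]3(C)CCC24OCCO4 | intermediate
35 | 6β,19-diol bis-ketal | CC1=C(CCC2(C)OCCO2)[C@@]3(C)CCC4(OCCO4)[C@](C)(CO)[C@@H]3[C@H](O)C1 | intermediate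
36 | isovaleric anhydride | CC(C)CC(=O)OC(=O)CC(C)C | starting material
37 | 19-O-isovalerate of 35 | CC1=C(CCC2(C)OCCO2)[C@@]3(C)CCC4(OCCO4)[C@](C)(COC(=O)CC(C)C)[C@@H]3[C@H](O)C1 | intermediate
38 | 6β-hydroxy-19-isovaleryloxy-14,15-dinorlabd-8-ene-3,13-dione | CC1=C(CCC(C)=O)[C@@]2(C)CCC(=O)[C@](C)(COC(=O)CC(C)C)[C@@H]2[C@H](O)C1 | intermediate
39 | allyl diethylphosphonoacetate | CCOP(=O)(CC(=O)OCC=C)OCC | starting material
40 | allyl (13E)-6β-hydroxy-19-isovaleryloxy-3-oxolabda-8,13-dien-15-oate | CC1=C(CC/C(C)=C/C(=O)OCC=C)[C@@]2(C)CCC(=O)[C@](C)(COC(=O)CC(C)C)[C@@H]2[C@H](O)C1 | intermediate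
41 | allyl (13E)-3α,6β-dihydroxy-19-isovaleryloxylabda-8,13-dien-15-oate | CC1=C(CC/C(C)=C/C(=O)OCC=C)[C@@]2(C)CC[C@@H](O)[C@](C)(COC(=O)CC(C)C)[C@@H]2[C@H](O)C1 | intermediate
42 | allyl (13E)-6β-hydroxy-3α,19-bis(isovaleryloxy)labda-8,13-dien-15-oate | CC1=C(CC/C(C)=C/C(=O)OCC=C)[C@@]2(C)CC[C@@H](OC(=O)CC(C)C)[C@](C)(COC(=O)CC(C)C)[C@@H]2[C@H](O)C1 | intermediate
43 | (13E)-6β-hydroxy-3α,19-bis(isovaleryloxy)labda-8,13-dien-15-oic acid (CNP0333611.1) | CC1=C(CC/C(C)=C/C(=O)O)[C@@]2(C)CC[C@@H](OC(=O)CC(C)C)[C@](C)(COC(=O)CC(C)C)[C@@H]2[C@H](O)C1 | target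

Total step count: 25.
Longest linear sequence: 25 steps (1 to 43); the alkylborane 33 is made in the coupling flask.

Steps most likely to fail

Step 5. The reduction may run past the intended stage, with loss of the C3 methoxy group or hydrogenolysis of a benzylic C–O bond. The dienolate may be protonated instead of methylated. Methylation may also occur mainly syn to the C6 oxygen, which leaves an acid that cannot lactonise. The fallback sets out from 8 and comes back at 13. Lactone 8 is opened with pyrrolidine (2-hydroxypyridine cat., toluene, 80 °C) to the ring-opened hydroxy pyrrolidine amide F1. After both hydroxyls are deprotonated with n-BuLi, the benzamide is reduced and methylated as its amide enolate (K, NH3/THF, t-BuOH 1 equiv, −78 °C; MeI), a Birch alkylation mode known to retain ortho-methoxy groups, giving the C4-methylated dihydro amide F2. Aqueous oxalic acid then hydrolyses the enol ether and drives N-to-O acyl transfer onto the cis 6β-hydroxyl with loss of pyrrolidine, giving 13; the C4 epimer cannot close and is separated as the amide.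

Step 9. Methylene transfer to the tetrasubstituted alkene may be slow, so that O-methylation of the zinc alkoxides by the carbenoid competes, or part of the delivery may occur on the α face.

Step 18. Oxidative addition and transmetalation at the hindered tetrasubstituted triflate may be slow, so that reduction of the triflate or β-hydride loss from the alkyl group takes over. The fallback sets out from 29 and comes back at 34. [2-(2-Methyl-1,3-dioxolan-2-yl)ethyl]magnesium bromide F3, made from 2-(2-bromoethyl)-2-methyl-1,3-dioxolane and Mg, is transmetalated with CeCl3 (THF, −78 °C) and added to the C9 ketone of 29 to give the 9-hydroxy-9-alkyl tertiary alcohol F4; organocerium reagents add to hindered, enolisable ketones and should spare the hindered lactone. Dehydration with SOCl2/pyridine (0 °C) toward the tetrasubstituted Zaitsev alkene gives 34.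

Further compounds
F1 | step 5 | ring-opened 6β,9α-dihydroxy aryl pyrrolidine amide | COc1ccc2[C@H](O)CC[C@@H](O)c2c1C(=O)N1CCCC1
F2 | step 5 | 4α-methyl-3-methoxy-2,5(10)-diene-6β,9α-dihydroxy pyrrolidine amide | C[C@@]1(C(=O)N3CCCC3)C2=C(CC=C1OC)[C@H](O)CC[C@H]2O
F3 | step 18 | [2-(2-methyl-1,3-dioxolan-2-yl)ethyl]magnesium bromide | CC1(CC[Mg]Br)OCCO1
F4 | step 18 | 9-hydroxy-8-methyl-9-[2-(2-methyl-1,3-dioxolan-2-yl)ethyl]-19,6β-olide | C[C@]12[C@@H]3[C@H](OC1=O)CC(C)C(O)(CCC5(C)OCCO5)[C@@]3(C)CCC24OCCO4
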